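| flask | left-handed substrate | right-handed substrate | coupling partner | precatalyst | remark | time |
|---|---|---|---|---|---|---|
| larch | 0.20 M | 0.20 M | 0.50 M | 5 mM | the very flask that is asked about, followed so far |  |
| elm | 0.13 M | 0.13 M | 0.50 M | 5 mM | run made earlier |  |
| flask | 0.20 M | 0.20 M | 0.500 M | 5.0 mM |  | 25 min |

| run | time / min | left-handed product / % | right-handed product / % |
|---|---|---|---|
| larch | 0.417 | 4.8 | 1.9 |
| larch | 0.667 | 6.9 | 4.0 |
| larch | 1.00 | 13.9 | 4.9 |
| larch | 1.33 | 17.0 | 7.7 |
| larch | 2.00 | 21.9 | 10.7 |
| larch | 3.00 | 28.8 | 15.7 |
| larch | 5.00 | 36.1 | 21.5 |
| elm | 4.00 | 35.7 | 17.9 |
| elm | 8.00 | 44.6 | 28.9 |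
| elm | 10.0 | 46.1 | 31.6 |
| elm | 15.0 | 49.2 | 38.2 |
| elm | 20.0 | 49.9 | 39.2 |
| elm | 25.0 | 50.4 | 41.7 |

(standard deviation of a reading: 1 percentage point)

- left-handed product and right-handed product together, in percent of the left-handed substrate and right-handed substrate charged together, at 25 min
- excess of left-handed product over right-handed product in the product at 25 min
- whether the exchange between left-handed substrate and right-handed substrate keeps pace with the reaction: how far the product's excess at 25 min gets from its value without exchange to its value with instant exchange (above 80% keeps pace, below 20% hardly takes part, else lags behind)

- coupling partner is single-handed; left-handed substrate and right-handed substrate are mirror images of each other, charged as a racemate, each of them at the stated concentration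
- the analysis behind the earlier runs scatters by 1 percentage point, standard deviation
- an excess is the difference of the two amounts in percent of their sum
- an excess is below zero if the other one leads
- the handed part of coupling partner does not stay in what it makes, so the products of the two hands are mirror images too

1. In elm the left-handed product reads 50.4% at 25.0 min, within the scatter of 1 percentage point of the 50.0% one hand can give. I see no crossing between the hands, so I rank exchange below every other rung and answer "hardly takes part".

2. Let f_L and f_R be the fractions of each hand's substrate left, each one minus twice its product's reading. Larch up to 2.00 min gives a mean apparent first-order constant of 0.288 min⁻¹ for the left hand, taken over a falling amount of coupling partner, and so an apparent half-life of 2.41 min. The right hand's mean apparent constant over the same span is 0.120 min⁻¹, an apparent half-life of 5.78 min, which is slower.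

3. Both hands meet the same coupling partner, so it drops out of the selectivity factor s, the ratio of ln f_L to ln f_R. Larch at 5.00 min reads s = 2.28. Without exchange, f_R is then f_L raised to the inverse of s.

4. The next rung is the partner's decline. Its charge exceeds the substrates' 0.400 M, so substrate is the limiting reagent, but the rates sink with the partner. Larch holds 0.270 M at 5.00 min, and 0.100 M would remain at full conversion. Scaling the right-hand constant to the mean of these gives 0.0512 min⁻¹. So at 25 min I reckon f_R = 20.5% and, through s, f_L = 2.70%. That means a yield of 88.4% and an excess of 10.1%.

5. The forecast says 87% (82% to 91%), 12% (9% to 16%) and hardly takes part, since “each hand simply follows its own kinetics”. Its excess is higher than mine.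

6. The flask gives 88.7%, 13.0% and hardly takes part, 6.1% of the way.

    coupling partner + precatalyst → racemization catalyst + spent reagent (k = 0.00560 L mol⁻¹ s⁻¹)
    coupling partner + right-handed substrate → right-handed product (k = 0.00470 L mol⁻¹ s⁻¹)
    left-handed substrate + racemization catalyst ⇌ right-handed substrate + racemization catalyst, rate k3*[racemization catalyst]*[left-handed substrate] forward; the back reaction follows from the equilibrium constant (k = 0.0300 L mol⁻¹ s⁻¹)
    coupling partner + left-handed substrate → left-handed product (k = 0.0120 L mol⁻¹ s⁻¹)

In the flask, half of the left-handed turnover is done by 2.34 min, and racemization catalyst stands at 29.1% of the catalyst charged at 2.50 min. At 25.0 min, 3.1% of the left-handed substrate remains, for which s gives 21.8% of the right-handed substrate, and the flask holds less, 19%. In the neighbour flask charged with 0.12 M of coupling partner, 61% of the left-handed substrate remains, for which s gives 80.5%, and that neighbour holds 81% of the right-handed substrate.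

The readings come from a simulation with constants of no real substance; the scatter is artificial.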